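**Plan**

- Quinone numbering: Q1 bears the 2‑tert‑prenylindole (indole A), Q2 OMe, Q3 C=O, Q4 bears indole B, Q5 OMe, Q6 C=O. The ring is an ene‑dione half Q3–Q4–Q5–Q6 joined to a two‑carbon half Q1–Q2, and each half carries one indole and one methoxy group.
- Retrosynthesis: after removal of two N‑protecting groups, the quinone is cut at Q6–Q1 and Q2–Q3. This gives a maleoylcobalt complex of a methoxy(indolyl)cyclobutenedione (Q3–Q6 bonded) and an indolyl methoxyalkyne.
- Further cuts: the indole B C3–Q4 bond (3‑lithioindole plus dimethyl squarate), the indole A C3–Q1 bond (Negishi coupling) and the C2–C3 bond of indole A (Madelung closure).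
- Forward: the pyrrole ring of indole A closes first and the alkyne is attached; the squarate is arylated; the quinone ring closes last, directly at the quinone oxidation level; fluoride then frees both N–H groups.
- The target has no stereocentre. The only selectivity to secure is the 2,5‑placement of the methoxy groups, which is decided in the annulation.

Key step: step 8

Remark: indole B carries a triisopropylsilyl group (it blocks C2 and allows clean C3 lithiation); indole A carries SEM, which is slim enough for the nitrogen next to the quaternary carbon.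
Remark: complex 21 is assumed to be the neutral octahedral chloro(dimethylglyoxime)(pyridine) maleoyl complex of trivalent cobalt; adduct 18 is racemic and its stereocentre disappears within the same step.

**Route**

Step 1
Reactants: 1 2,2-dimethylbut-3-enoic acid; 2 o-toluidine (2-methylaniline)
Product: 4 N-(2-methylphenyl)-2,2-dimethylbut-3-enamide, via 2,2-dimethylbut-3-enoyl chloride 3 (not isolated)
Conditions: (COCl)2, cat. DMF, CH2Cl2, 0 °C → rt; then 2, Et3N, CH2Cl2, 0 °C → rt
Reagents that add atoms: none
Why: Acid chloride formation followed by Schotten–Baumann-type N-acylation; the α-quaternary acid cannot enolise, so the β,γ-alkene cannot move into conjugation.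

Step 2
Reactants: 4 N-(2-methylphenyl)-2,2-dimethylbut-3-enamide
Product: 6 2-(2-methylbut-3-en-2-yl)-1H-indole, via dilithiated amide 5 (not isolated)
Conditions: n-BuLi (3 equiv), THF, −20 °C → rt; aq. NH4Cl
Reagents that add atoms: none
Why: Madelung indole synthesis in its organolithium variant: the benzylic carbanion of 5 attacks the non-enolisable amide carbonyl (five-membered ring closure) and loss of the oxygen as lithium hydroxide aromatises the ring, a cyclisation that is well established for tert-alkyl amides of o-toluidine.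

Step 3
Reactants: 6 2-(2-methylbut-3-en-2-yl)-1H-indole
Product: 7 2-(2-methylbut-3-en-2-yl)-1-{[2-(trimethylsilyl)ethoxy]methyl}indole
Conditions: NaH, DMF, 0 °C; SEMCl, 0 °C → rt
Reagents that add atoms: 2-(trimethylsilyl)ethoxymethyl chloride (SEMCl), C[Si](C)(C)CCOCCl
Why: N-alkylation of the sodium indolide (SN2 on a highly reactive α-chloro ether), which should tolerate the neighbouring quaternary carbon because the electrophilic carbon is primary and unbranched.

Step 4
Reactants: 7 2-(2-methylbut-3-en-2-yl)-1-{[2-(trimethylsilyl)ethoxy]methyl}indole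
Product: 8 3-iodo-2-(2-methylbut-3-en-2-yl)-1-{[2-(trimethylsilyl)ethoxy]methyl}indole
Conditions: NIS, DMF, 0 °C, dark
Reagents that add atoms: N-iodosuccinimide (NIS), O=C1CCC(=O)N1I
Why: Electrophilic aromatic iodination at C3, the most nucleophilic position of an N-alkylindole and far more reactive than the isolated vinyl group.

Step 5
Reactants: 8 3-iodo-2-(2-methylbut-3-en-2-yl)-1-{[2-(trimethylsilyl)ethoxy]methyl}indole; 9 2-chloro-1,1-dimethoxyethane (chloroacetaldehyde dimethyl acetal)
Product: 12 3-(methoxyethynyl)-2-(2-methylbut-3-en-2-yl)-1-{[2-(trimethylsilyl)ethoxy]methyl}indole, via lithium methoxyacetylide 10 (not isolated), via methoxyethynylzinc chloride 11 (not isolated)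
Conditions: 9, LiNEt2 (3 equiv), THF, 0 °C; ZnCl2, 0 °C; then 8, Pd(PPh3)4 (5 mol %), THF, rt → 45 °C; aq. NaHCO3, Et3N-deactivated silica
Reagents that add atoms: none
Why: Twofold base-induced elimination (methanol, then HCl) converts 9 into the lithium acetylide, transmetalation to zinc tames its basicity, and Negishi coupling at zerovalent palladium is the known way from alkoxyethynylzinc chlorides and aryl iodides to aryl alkynyl ethers, the linear alkynyl group being small enough for the position next to the quaternary carbon.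

Step 6
Reactants: 13 indole
Product: 15 3-bromo-1-(triisopropylsilyl)indole, via 1-(triisopropylsilyl)indole 14 (not isolated)
Conditions: n-BuLi, THF, −78 → −10 °C; TIPSCl, 0 °C; then NBS, −78 °C → rt
Reagents that add atoms: chlorotriisopropylsilane (TIPSCl), CC(C)[Si](Cl)(C(C)C)C(C)C; N-bromosuccinimide (NBS), O=C1CCC(=O)N1Br
Why: N-silylation of lithium indolide followed in the same flask by electrophilic bromination, which the bulky silyl group directs cleanly to C3.

Step 7
Reactants: 15 3-bromo-1-(triisopropylsilyl)indole; 16 dimethyl squarate (3,4-dimethoxycyclobut-3-ene-1,2-dione)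
Product: 19 3-methoxy-4-[1-(triisopropylsilyl)indol-3-yl]cyclobut-3-ene-1,2-dione, via 3-lithio-1-(triisopropylsilyl)indole 17 (not isolated), via lithium cyclobutenolate adduct 18 (not isolated)
Conditions: t-BuLi (2 equiv), THF, −78 °C; 16, THF, −78 °C; (CF3CO)2O, −78 °C; aq. NH4Cl
Reagents that add atoms: water, O
Why: Bromine–lithium exchange gives a C3-lithioindole that the silyl group keeps from migrating to C2, and its 1,2-addition to one squarate carbonyl followed by trifluoroacetylation, ionisation, capture by water and loss of methanol is the established carbonyl-transposition route from dialkyl squarates to 3-aryl-4-alkoxycyclobutenediones.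

Step 8
Reactants: 19 3-methoxy-4-[1-(triisopropylsilyl)indol-3-yl]cyclobut-3-ene-1,2-dione; 12 3-(methoxyethynyl)-2-(2-methylbut-3-en-2-yl)-1-{[2-(trimethylsilyl)ethoxy]methyl}indole
Product: 22 2,5-dimethoxy-3-[1-(triisopropylsilyl)indol-3-yl]-6-[2-(2-methylbut-3-en-2-yl)-1-{[2-(trimethylsilyl)ethoxy]methyl}indol-3-yl]cyclohexa-2,5-diene-1,4-dione, via (maleoyl)CoCl(PPh3)2 complex 20 (not isolated), via (maleoyl)CoCl(dimethylglyoxime)(pyridine) complex 21 (not isolated)
Conditions: ClCo(PPh3)3 (1.1 equiv), PhH, rt → 50 °C; dimethylglyoxime, pyridine, rt; hexane wash of the crude solid; then 12, ZnCl2, CH2Cl2, 0 °C → rt; air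
Reagents that add atoms: none
Why: Monovalent cobalt of ClCo(PPh3)3 inserts oxidatively into the Q3–Q6 bond between the two carbonyls of 19 to give the five-membered maleoyl metallacycle 20 of trivalent cobalt, and exchange of the phosphines for dimethylglyoxime and pyridine gives the octahedral complex 21. With ZnCl2 as activator the alkyne 12 inserts into the Co–C(Q6) acyl bond (Q6–Q1 formed) to give a seven-membered cobaltacycle, and C–C reductive elimination forms Q2–Q3 and releases the quinone while cobalt returns to the monovalent state. The closest known reaction type is the benzoquinone synthesis from maleoylcobalt dimethylglyoxime complexes and alkynes under Lewis acid activation, a metal-mediated formal [4+2] annulation. The one new ring, the six-membered quinone, closes by reductive elimination from the seven-membered metallacycle, already at the quinone oxidation level, and no stereocentre is formed. The step needs the 2,5- and not the 2,6-orientation of the methoxy groups, so the nucleophilic alkyne carbon Q1 (β to the alkyne oxygen) has to bond to acyl Q6; this should be favoured because Q3 is the vinylogous-ester carbonyl of the Q5 methoxy group and hence the weaker electrophile, whereas the Q6 carbonyl oxygen and the adjacent Q5 methoxy oxygen can chelate ZnCl2 in a five-membered ring. At the crowded C3 of indole A the linear alkyne is the smallest possible carbon substituent, so the strain between the tert-prenyl group and the quinone arises only in the product-forming closure.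

Step 9
Reactants: 22 2,5-dimethoxy-3-[1-(triisopropylsilyl)indol-3-yl]-6-[2-(2-methylbut-3-en-2-yl)-1-{[2-(trimethylsilyl)ethoxy]methyl}indol-3-yl]cyclohexa-2,5-diene-1,4-dione
Product: 23 2,5-dimethoxy-3-(1H-indol-3-yl)-6-[2-(2-methylbut-3-en-2-yl)-1H-indol-3-yl]cyclohexa-2,5-diene-1,4-dione (CNP0103667.0)
Conditions: Bu4NF (excess), THF, 0 → 55 °C; AcOH quench
Reagents that add atoms: none
Why: Fluoride-induced desilylation cleaves the N–Si bond of indole B directly and fragments the SEM group of indole A (attack at silicon, loss of ethene and formaldehyde), both helped by the fact that each indole nitrogen is a vinylogous amide nitrogen of the quinone and so a good leaving group.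

**Compound list**

1 | 2,2-dimethylbut-3-enoic acid | C=CC(C)(C)C(=O)O | starting material
2 | o-toluidine (2-methylaniline) | Cc1ccccc1N | starting material
3 | 2,2-dimethylbut-3-enoyl chloride | C=CC(C)(C)C(=O)Cl | intermediate
4 | N-(2-methylphenyl)-2,2-dimethylbut-3-enamide | C=CC(C)(C)C(=O)Nc1ccccc1C | intermediate
5 | N-lithio-N-[2-(lithiomethyl)phenyl]-2,2-dimethylbut-3-enamide (dilithiated amide) | [Li]Cc1ccccc1N([Li])C(=O)C(C)(C)C=C | intermediate
6 | 2-(2-methylbut-3-en-2-yl)-1H-indole | C=CC(C)(C)c1cc2ccccc2[nH]1 | intermediate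
7 | 2-(2-methylbut-3-en-2-yl)-1-{[2-(trimethylsilyl)ethoxy]methyl}indole | C=CC(C)(C)c1cc2ccccc2n1COCC[Si](C)(C)C | intermediate
8 | 3-iodo-2-(2-methylbut-3-en-2-yl)-1-{[2-(trimethylsilyl)ethoxy]methyl}indole | C=CC(C)(C)c1c(I)c2ccccc2n1COCC[Si](C)(C)C | intermediate
9 | 2-chloro-1,1-dimethoxyethane | COC(CCl)OC | starting material
10 | lithium methoxyacetylide | [Li]C#COC | intermediate
11 | methoxyethynylzinc chloride | COC#C[Zn]Cl | intermediate
12 | 3-(methoxyethynyl)-2-(2-methylbut-3-en-2-yl)-1-{[2-(trimethylsilyl)ethoxy]methyl}indole | C=CC(C)(C)c1n(COCC[Si](C)(C)C)c2ccccc2c1C#COC | intermediate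
13 | indole | c1ccc2[nH]ccc2c1 | starting material
14 | 1-(triisopropylsilyl)indole | CC(C)[Si](C(C)C)(C(C)C)n1ccc2ccccc21 | intermediate
15 | 3-bromo-1-(triisopropylsilyl)indole | CC(C)[Si](C(C)C)(C(C)C)n1cc(Br)c2ccccc21 | intermediate
16 | dimethyl squarate | COC1=C(OC)C(=O)C1=O | starting material
17 | 3-lithio-1-(triisopropylsilyl)indole | [Li]c1cn([Si](C(C)C)(C(C)C)C(C)C)c2ccccc12 | intermediate
18 | lithium 2,3-dimethoxy-4-oxo-1-[1-(triisopropylsilyl)indol-3-yl]cyclobut-2-en-1-olate (racemic) | COC1=C(OC)C(O[Li])(c2cn([Si](C(C)C)(C(C)C)C(C)C)c3ccccc23)C1=O | intermediate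
19 | 3-methoxy-4-[1-(triisopropylsilyl)indol-3-yl]cyclobut-3-ene-1,2-dione | COC1=C(c2cn([Si](C(C)C)(C(C)C)C(C)C)c3ccccc23)C(=O)C1=O | intermediate
20 | chloro{2-methoxy-3-[1-(triisopropylsilyl)indol-3-yl]maleoyl}bis(triphenylphosphine)cobalt | COC1=C(c2cn([Si](C(C)C)(C(C)C)C(C)C)c3ccccc23)C(=O)[Co-2](Cl)([P+](c2ccccc2)(c2ccccc2)c2ccccc2)([P+](c2ccccc2)(c2ccccc2)c2ccccc2)C1=O | intermediate
21 | chloro(dimethylglyoxime)(pyridine){2-methoxy-3-[1-(triisopropylsilyl)indol-3-yl]maleoyl}cobalt | COC1=C(c2cn([Si](C(C)C)(C(C)C)C(C)C)c3ccccc23)C(=O)[Co-3]2(Cl)([n+]3ccccc3)([N+](O)=C(C)C(C)=[N+]2O)C1=O | intermediate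
22 | 2,5-dimethoxy-3-[1-(triisopropylsilyl)indol-3-yl]-6-[2-(2-methylbut-3-en-2-yl)-1-{[2-(trimethylsilyl)ethoxy]methyl}indol-3-yl]cyclohexa-2,5-diene-1,4-dione | C=CC(C)(C)c1n(COCC[Si](C)(C)C)c2ccccc2c1C1=C(OC)C(=O)C(c2cn([Si](C(C)C)(C(C)C)C(C)C)c3ccccc23)=C(OC)C1=O | intermediate
23 | 2,5-dimethoxy-3-(1H-indol-3-yl)-6-[2-(2-methylbut-3-en-2-yl)-1H-indol-3-yl]cyclohexa-2,5-diene-1,4-dione | C=CC(C)(C)c1[nH]c2ccccc2c1C1=C(OC)C(=O)C(c2c[nH]c3ccccc23)=C(OC)C1=O | target

**Step count and risks**

Total step count: 9. Longest linear sequence: 7 steps (steps 1, 2, 3, 4, 5, 8, 9); the indole B branch (steps 6, 7) joins at step 8.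

Steps most likely to fail:

1. Step 8. The acyl–alkyne bond may form with the wrong pairing (Q1 to Q3), which would give the 2,6-dimethoxy orientation. Alkyne uptake at the crowded cobalt centre may also be so slow that Lewis-acid-induced hydration or oligomerisation of the ynol ether wins. The fallback sets out from 13 and 6 and returns to the route at 23. Acid-promoted conjugate addition of indole 13 to 2,5-dichloro-1,4-benzoquinone (AcOH, THF) and re-oxidation with DDQ should give 2,5-dichloro-3-(1H-indol-3-yl)cyclohexa-2,5-diene-1,4-dione F1. A second acid-promoted addition, now of 6, and DDQ oxidation should give 2,5-dichloro-3-(1H-indol-3-yl)-6-[2-(2-methylbut-3-en-2-yl)-1H-indol-3-yl]cyclohexa-2,5-diene-1,4-dione F2. NaOMe in MeOH then replaces both chlorides by addition–elimination and gives 23. The 2,5-relationship is fixed by the halogen positions of the starting quinone and no protecting group is needed.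

2. Step 9. Cleavage of the SEM group at the hindered nitrogen of indole A may be slow, while basic fluoride exchanges or hydrolyses the quinone methoxy groups at Q2 and Q5 by addition–elimination. The fallback sets out from 22 and returns at 23; it accepts the hydrolysis and restores the ethers at the end. Aqueous NaOH in THF/MeOH should cleave both methyl ethers and the N–Si bond to give 2,5-dihydroxy-3-(1H-indol-3-yl)-6-[2-(2-methylbut-3-en-2-yl)-1-{[2-(trimethylsilyl)ethoxy]methyl}indol-3-yl]cyclohexa-2,5-diene-1,4-dione F3. Its dianion is inert to nucleophiles, so forcing Bu4NF (DMF, 80 °C) can remove the SEM group and give 2,5-dihydroxy-3-(1H-indol-3-yl)-6-[2-(2-methylbut-3-en-2-yl)-1H-indol-3-yl]cyclohexa-2,5-diene-1,4-dione F4. F4 must be kept away from strong acid, which would cyclise the vinyl group onto a hydroxyl. O-methylation of the two vinylogous acid hydroxyls with Me3SiCHN2 (MeOH/toluene) then gives 23.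

3. Step 5. The ynol ether may be lost by protonolysis or hydration during coupling and purification. Oxidative addition and transmetalation next to the quaternary carbon may be slow, and Heck-type carbopalladation of the pendant vinyl group may compete. The fallback sets out from 6 and returns at 12; it builds the alkyne by elimination instead of cross-coupling. Et2AlCl-mediated Friedel–Crafts acylation of 6 with methoxyacetyl chloride (CH2Cl2, 0 °C) should give 2-methoxy-1-[2-(2-methylbut-3-en-2-yl)-1H-indol-3-yl]ethan-1-one F5. N-alkylation (NaH, SEMCl, DMF) should give 2-methoxy-1-[2-(2-methylbut-3-en-2-yl)-1-{[2-(trimethylsilyl)ethoxy]methyl}indol-3-yl]ethan-1-one F6. Enolate trapping (KN(SiMe3)2, PhNTf2, THF, −78 °C) should give 2-methoxy-1-[2-(2-methylbut-3-en-2-yl)-1-{[2-(trimethylsilyl)ethoxy]methyl}indol-3-yl]ethenyl trifluoromethanesulfonate F7, whose alkene geometry is not controlled and does not matter. Elimination with KOt-Bu (THF, −78 °C) then gives the ynol ether 12.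

**Further compounds**

F1 | step 8 | 2,5-dichloro-3-(1H-indol-3-yl)cyclohexa-2,5-diene-1,4-dione | O=C1C=C(Cl)C(=O)C(c2c[nH]c3ccccc23)=C1Cl
F2 | step 8 | 2,5-dichloro-3-(1H-indol-3-yl)-6-[2-(2-methylbut-3-en-2-yl)-1H-indol-3-yl]cyclohexa-2,5-diene-1,4-dione | O=C1C(c2c(C(C)(C)C=C)[nH]c3ccccc23)=C(Cl)C(=O)C(c2c[nH]c3ccccc23)=C1Cl
F3 | step 9 | 2,5-dihydroxy-3-(1H-indol-3-yl)-6-[2-(2-methylbut-3-en-2-yl)-1-{[2-(trimethylsilyl)ethoxy]methyl}indol-3-yl]cyclohexa-2,5-diene-1,4-dione | C=CC(C)(C)c1n(COCC[Si](C)(C)C)c2ccccc2c1C1=C(O)C(=O)C(c2c[nH]c3ccccc23)=C(O)C1=O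
F4 | step 9 | 2,5-dihydroxy-3-(1H-indol-3-yl)-6-[2-(2-methylbut-3-en-2-yl)-1H-indol-3-yl]cyclohexa-2,5-diene-1,4-dione | C=CC(C)(C)c1[nH]c2ccccc2c1C1=C(O)C(=O)C(c2c[nH]c3ccccc23)=C(O)C1=O
F5 | step 5 | 2-methoxy-1-[2-(2-methylbut-3-en-2-yl)-1H-indol-3-yl]ethan-1-one | C=CC(C)(C)c1[nH]c2ccccc2c1C(=O)COC
F6 | step 5 | 2-methoxy-1-[2-(2-methylbut-3-en-2-yl)-1-{[2-(trimethylsilyl)ethoxy]methyl}indol-3-yl]ethan-1-one | C=CC(C)(C)c1n(COCC[Si](C)(C)C)c2ccccc2c1C(=O)COC
F7 | step 5 | 2-methoxy-1-[2-(2-methylbut-3-en-2-yl)-1-{[2-(trimethylsilyl)ethoxy]methyl}indol-3-yl]ethenyl trifluoromethanesulfonate | C=CC(C)(C)c1n(COCC[Si](C)(C)C)c2ccccc2c1C(OS(=O)(=O)C(F)(F)F)=COC
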